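**Retrosynthetic overview**
1. Target ⇐ andrographolide by 3,19-acetonide formation, 14-O-acetylation and acetonide hydrolysis.
2. Butenolide ring (formed last) ⇐ Pd-carbonylative lactonisation of an (E)-C13 vinyl iodide ⇐ syn-hydrostannation/iodination of a C12-alkyne 14,15-diol.
3. C3-OH and C19-OH ⇐ hydride reduction of a 3-oxo-19-ester; C4 quaternary centre ⇐ face-selective C-methylation of the cyclic β-keto ester.
4. Rings A then B, in one cascade ⇐ proposed enantioselective Mg-bisoxazoline/cobaloxime radical Heck-type bicyclisation of an acyclic α-bromo β-keto ester dienyne (sets C5, C9, C10 and the exocyclic alkene).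
5. Acyclic chain ⇐ ethyl acetoacetate dianion + allylic bromide ⇐ SeO2 oxidation ⇐ geranyl bromide + (S)-alkyne from (R)-glyceraldehyde acetonide (source of C14).

Numbering: labdane numbering is used for the terpenoid carbons (C1–C10 decalin, C17 exocyclic methylene, C18/C19 on C4, C20 on C10, C11–C16 side chain); α is the face that carries the C10 methyl group.

Assumption: the facial sense of the (S,S)-ligand in step 7 (and of (−)-8-phenylmenthol in its fallback) is taken from a face-shielding model and from memory of related auxiliary work; if experiment shows the opposite sense, the mirror-image ligand (auxiliary) is used.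

**Step 1**
Reactants: 1 (R)-2,2-dimethyl-1,3-dioxolane-4-carbaldehyde
Product: 2 (S)-4-ethynyl-2,2-dimethyl-1,3-dioxolane
Conditions: Ohira–Bestmann reagent, K2CO3, MeOH, 0 °C to rt
Reagents that add atoms: dimethyl (1-diazo-2-oxopropyl)phosphonate (Ohira–Bestmann reagent), CC(=O)C(=[N+]=[N-])P(=O)(OC)OC
Why: Seyferth–Gilbert homologation (Ohira–Bestmann variant) turns the aldehyde into the terminal alkyne under mild carbonate conditions that do not epimerise the α-alkoxy centre, so the future C14 stereocentre comes from the chiral pool (R becomes S only through a CIP priority change).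

**Step 2**
Reactants: 2 (S)-4-ethynyl-2,2-dimethyl-1,3-dioxolane; 3 geranyl bromide
Product: 4 (4S)-4-[(4E)-5,9-dimethyldeca-4,8-dien-1-yn-1-yl]-2,2-dimethyl-1,3-dioxolane
Conditions: CuI (10 mol%), n-Bu4NI (10 mol%), K2CO3, DMF, rt
Reagents that add atoms: none
Why: Copper-acetylide allylic substitution (copper-catalysed alkyne–allyl halide coupling) at the primary carbon of geranyl bromide forms the C11–C12 bond and gives the skipped enyne with the E-alkene retained.

**Step 3**
Reactants: 4 skipped dienyne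
Product: 5 (2E,6E)-10-[(4S)-2,2-dimethyl-1,3-dioxolan-4-yl]-2,6-dimethyldeca-2,6-dien-9-yn-1-ol
Conditions: SeO2 (10 mol%), t-BuOOH, salicylic acid (10 mol%), CH2Cl2, 0 °C to rt
Reagents that add atoms: tert-butyl hydroperoxide, CC(C)(C)OO
Why: Catalytic SeO2/t-BuOOH allylic oxidation (ene reaction then [2,3]-sigmatropic shift) hydroxylates the E-methyl of the most accessible terminal trisubstituted alkene, giving the (E)-allylic alcohol whose carbinol carbon becomes C1.

**Step 4**
Reactants: 5 (E,E)-allylic alcohol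
Product: 6 (4S)-4-[(4E,8E)-10-bromo-5,9-dimethyldeca-4,8-dien-1-yn-1-yl]-2,2-dimethyl-1,3-dioxolane
Conditions: CBr4, PPh3, CH2Cl2, −20 °C
Reagents that add atoms: tetrabromomethane, BrC(Br)(Br)Br
Why: Appel bromination converts the primary allylic alcohol into the bromide under neutral conditions at low temperature without allylic transposition or loss of the acetonide.

**Step 5**
Reactants: 6 allylic bromide; 7 ethyl acetoacetate
Product: 9 ethyl (6E,10E)-14-[(4S)-2,2-dimethyl-1,3-dioxolan-4-yl]-6,10-dimethyl-3-oxotetradeca-6,10-dien-13-ynoate, via ethyl acetoacetate sodium lithium dianion 8 (not isolated)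
Conditions: 7, NaH, THF, 0 °C; n-BuLi, 0 °C; then 6, 0 °C; aq NH4Cl
Reagents that add atoms: none
Why: Weiler γ-alkylation of the acetoacetate dianion, in which the more basic terminal carbanion of 8 displaces the allylic bromide (SN2) to form the C1–C2 bond and complete the carbon chain.

**Step 6**
Reactants: 9 polyene β-keto ester
Product: 10 ethyl (6E,10E)-2-bromo-14-[(4S)-2,2-dimethyl-1,3-dioxolan-4-yl]-6,10-dimethyl-3-oxotetradeca-6,10-dien-13-ynoate (both C2 epimers)
Conditions: NBS, Mg(ClO4)2 (20 mol%), MeCN, 0 °C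
Reagents that add atoms: N-bromosuccinimide, O=C1CCC(=O)N1Br
Why: Mg(ClO4)2-catalysed enol bromination of the β-keto ester is much faster than attack of NBS on the alkenes or the alkyne, and the uncontrolled C–Br centre is irrelevant because it becomes a planar radical.

**Step 7**
Reactants: 10 α-bromo β-keto ester
Product: 11 ethyl 3-oxo-trans-decalin-4-carboxylate with 10α-methyl, 5β-H, 9β-H, 8(17)-exocyclic methylene and 9α-{3-[(4S)-2,2-dimethyl-1,3-dioxolan-4-yl]prop-2-ynyl} side chain (C4–H, keto/enol and C4-epimer mixture)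
Conditions: Mg(NTf2)2 (30 mol%), (S,S)-t-Bu-bisoxazoline [2,2'-(propane-2,2-diyl)bis((4S)-4-tert-butyl-4,5-dihydrooxazole)] (33 mol%), Co(dmgH)2(py)Cl (5 mol%), i-Pr2NEt, 4 Å MS, CH2Cl2, 450 nm LED, −40 °C
Reagents that add atoms: none
Why: Proposed new method: an enantioselective radical Heck-type (dehydrobrominative) polyene bicyclisation under chiral magnesium Lewis acid/cobaloxime dual catalysis, in which the bisoxazoline–Mg chelate of the β-keto ester loses bromine to monovalent cobalt (generated from the cobaloxime, i-Pr2NEt and light) faster than free substrate does, the Mg-bound dicarbonyl radical (one face shielded by a tert-butyl group) closes ring A by chair 6-endo attack on C5, the C10 radical closes ring B by a second chair 6-endo attack on the E-alkene (10-Me/5-H trans, 9-H axial, side chain equatorial), and divalent cobalt abstracts a hydrogen atom from the least hindered C17 methyl of the tertiary C8 radical to give the exocyclic alkene while the trivalent cobalt hydride is deprotonated to close the cycle; the closest known reaction types are the chiral Mg–bisoxazoline atom-transfer radical cyclisation of α-bromo β-keto esters and the cobaloxime-catalysed alkyl-Heck cyclisation.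

**Step 8**
Reactants: 11 bicyclic β-keto ester
Product: 12 ethyl (1S,4aS,5R,8aS)-5-{3-[(4S)-2,2-dimethyl-1,3-dioxolan-4-yl]prop-2-yn-1-yl}-1,4a-dimethyl-6-methylidene-2-oxodecahydronaphthalene-1-carboxylate (4β-methyl, 4α-axial ester)
Conditions: MeI, K2CO3, acetone, rt
Reagents that add atoms: iodomethane, CI
Why: C-alkylation of the cyclic β-keto ester enolate, where MeI approaches the C3–C4 enolate from the β face opposite the axial C10 methyl group, so the new methyl is equatorial (C18) and the ester axial (C19), which sets the C4 quaternary centre.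

**Step 9**
Reactants: 12 methylated keto ester
Product: 14 (2S)-5-[(1R,4aS,5R,6R,8aS)-6-hydroxy-5-(hydroxymethyl)-5,8a-dimethyl-2-methylidenedecahydronaphthalen-1-yl]pent-3-yne-1,2-diol, via 3,19-diol 14,15-acetonide 13 (not isolated)
Conditions: LiAlH4, THF, −78 °C to rt; then 1 M aq HCl, THF, rt
Reagents that add atoms: none
Why: Hydride reduction in which axial delivery to the C3 ketone (the α face is blocked by the axial C4 ester) gives the equatorial 3α-alcohol and the ester becomes the C19 carbinol, followed by acetal hydrolysis of the terminal dioxolane in the acidic quench.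

**Step 10**
Reactants: 14 alkynyl tetraol
Product: 16 (2R,3E)-5-[(1R,4aS,5R,6R,8aS)-6-hydroxy-5-(hydroxymethyl)-5,8a-dimethyl-2-methylidenedecahydronaphthalen-1-yl]-3-iodopent-3-ene-1,2-diol, via C13 tributylvinylstannane 15 (not isolated)
Conditions: Bu3SnH, PdCl2(PPh3)2 (5 mol%), THF, 0 °C; then I2, 0 °C
Reagents that add atoms: iodine, [I][I]
Why: Palladium-catalysed syn-hydrostannation of the propargylic alcohol puts tin on C13 (next to the carbinol) and hydrogen on C12, and iododestannylation with retention fixes the trisubstituted alkene geometry (C11 trans to iodine).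

**Step 11**
Reactants: 16 (E)-vinyl iodide tetraol
Product: 17 andrographolide, (3E,4S)-3-{2-[(1R,4aS,5R,6R,8aS)-6-hydroxy-5-(hydroxymethyl)-5,8a-dimethyl-2-methylidenedecahydronaphthalen-1-yl]ethylidene}-4-hydroxyoxolan-2-one
Conditions: PdCl2(PPh3)2 (10 mol%), CO (1 atm), i-Pr2NEt, THF, 45 °C
Reagents that add atoms: carbon monoxide, [C-]#[O+]
Why: Palladium-catalysed carbonylative lactonisation (oxidative addition, CO insertion, acyl capture by the primary C15 hydroxyl to the five-membered lactone; the C14 hydroxyl would give a strained β-lactone) closes the ring with the alkene geometry retained.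

**Step 12**
Reactants: 17 andrographolide
Product: 18 3,19-O-isopropylidene-andrographolide
Conditions: 2,2-dimethoxypropane, PPTS (cat.), acetone, rt
Reagents that add atoms: 2,2-dimethoxypropane, COC(C)(C)OC
Why: Acetal exchange converts the C3/C19 1,3-diol into the six-membered acetonide, leaving only the C14 hydroxyl free because a lone secondary alcohol cannot form a cyclic acetal.

**Step 13**
Reactants: 18 3,19-O-isopropylidene-andrographolide
Product: 19 14-O-acetyl-3,19-O-isopropylidene-andrographolide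
Conditions: Ac2O, pyridine, DMAP (cat.), CH2Cl2, 0 °C
Reagents that add atoms: acetic anhydride, CC(=O)OC(C)=O
Why: DMAP-catalysed acylation of the only free hydroxyl, run cold and briefly so that base-induced elimination of the allylic acetate does not compete.

**Step 14**
Reactants: 19 14-O-acetyl-3,19-O-isopropylidene-andrographolide
Product: 20 14-O-acetylandrographolide (CNP0077248.1)
Conditions: AcOH/H2O (7:3), rt
Reagents that add atoms: none
Why: Mild acetal hydrolysis removes the acetonide while the allylic acetate, the lactone and the exocyclic alkene are untouched.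

**Compound list**
1 | (R)-2,2-dimethyl-1,3-dioxolane-4-carbaldehyde | O=C[C@H]1COC(C)(C)O1 | starting material
2 | (S)-4-ethynyl-2,2-dimethyl-1,3-dioxolane | C#C[C@H]1COC(C)(C)O1 | intermediate
3 | geranyl bromide, (2E)-1-bromo-3,7-dimethylocta-2,6-diene | CC(C)=CCC/C(C)=C/CBr | starting material
4 | (4S)-4-[(4E)-5,9-dimethyldeca-4,8-dien-1-yn-1-yl]-2,2-dimethyl-1,3-dioxolane | CC(C)=CCC/C(C)=C/CC#C[C@H]1COC(C)(C)O1 | intermediate
5 | (2E,6E)-10-[(4S)-2,2-dimethyl-1,3-dioxolan-4-yl]-2,6-dimethyldeca-2,6-dien-9-yn-1-ol | OC/C(C)=C/CC/C(C)=C/CC#C[C@H]1COC(C)(C)O1 | intermediate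
6 | (4S)-4-[(4E,8E)-10-bromo-5,9-dimethyldeca-4,8-dien-1-yn-1-yl]-2,2-dimethyl-1,3-dioxolane | BrC/C(C)=C/CC/C(C)=C/CC#C[C@H]1COC(C)(C)O1 | intermediate
7 | ethyl acetoacetate (ethyl 3-oxobutanoate) | CCOC(=O)CC(C)=O | starting material
8 | ethyl acetoacetate sodium lithium dianion | [Na+].[Li+].[CH2-]C(=O)[CH-]C(=O)OCC | intermediate
9 | ethyl (6E,10E)-14-[(4S)-2,2-dimethyl-1,3-dioxolan-4-yl]-6,10-dimethyl-3-oxotetradeca-6,10-dien-13-ynoate | CCOC(=O)CC(=O)CC/C(C)=C/CC/C(C)=C/CC#C[C@H]1COC(C)(C)O1 | intermediate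
10 | ethyl (6E,10E)-2-bromo-14-[(4S)-2,2-dimethyl-1,3-dioxolan-4-yl]-6,10-dimethyl-3-oxotetradeca-6,10-dien-13-ynoate (C2 epimers) | CCOC(=O)C(Br)C(=O)CC/C(C)=C/CC/C(C)=C/CC#C[C@H]1COC(C)(C)O1 | intermediate
11 | ethyl (4aR,5R,8aR)-5-{3-[(4S)-2,2-dimethyl-1,3-dioxolan-4-yl]prop-2-yn-1-yl}-4a-methyl-6-methylidene-2-oxodecahydronaphthalene-1-carboxylate (C1 epimers/enol; trans-decalin, 10α-Me, 5β-H, 9β-H) | C=C1CC[C@@H]2C(C(=O)OCC)C(=O)CC[C@@]2(C)[C@@H]1CC#C[C@H]3COC(C)(C)O3 | intermediate
12 | ethyl (1S,4aS,5R,8aS)-5-{3-[(4S)-2,2-dimethyl-1,3-dioxolan-4-yl]prop-2-yn-1-yl}-1,4a-dimethyl-6-methylidene-2-oxodecahydronaphthalene-1-carboxylate | C=C1CC[C@@H]2[C@](C)(C(=O)OCC)C(=O)CC[C@@]2(C)[C@@H]1CC#C[C@H]3COC(C)(C)O3 | intermediate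
13 | (1R,2R,4aS,5R,8aS)-5-{3-[(4S)-2,2-dimethyl-1,3-dioxolan-4-yl]prop-2-yn-1-yl}-1-(hydroxymethyl)-1,4a-dimethyl-6-methylidenedecahydronaphthalen-2-ol | C=C1CC[C@@H]2[C@](C)(CO)[C@H](O)CC[C@@]2(C)[C@@H]1CC#C[C@H]3COC(C)(C)O3 | intermediate
14 | (2S)-5-[(1R,4aS,5R,6R,8aS)-6-hydroxy-5-(hydroxymethyl)-5,8a-dimethyl-2-methylidenedecahydronaphthalen-1-yl]pent-3-yne-1,2-diol | C=C1CC[C@@H]2[C@](C)(CO)[C@H](O)CC[C@@]2(C)[C@@H]1CC#C[C@H](O)CO | intermediate
15 | (2R,3E)-5-[(1R,4aS,5R,6R,8aS)-6-hydroxy-5-(hydroxymethyl)-5,8a-dimethyl-2-methylidenedecahydronaphthalen-1-yl]-3-(tributylstannyl)pent-3-ene-1,2-diol | C=C1CC[C@@H]2[C@](C)(CO)[C@H](O)CC[C@@]2(C)[C@@H]1C/C=C(/[Sn](CCCC)(CCCC)CCCC)[C@H](O)CO | intermediate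
16 | (2R,3E)-5-[(1R,4aS,5R,6R,8aS)-6-hydroxy-5-(hydroxymethyl)-5,8a-dimethyl-2-methylidenedecahydronaphthalen-1-yl]-3-iodopent-3-ene-1,2-diol | C=C1CC[C@@H]2[C@](C)(CO)[C@H](O)CC[C@@]2(C)[C@@H]1C/C=C(/I)[C@H](O)CO | intermediate
17 | andrographolide | C=C1CC[C@@H]2[C@](C)(CO)[C@H](O)CC[C@@]2(C)[C@@H]1C/C=C1/C(=O)OC[C@H]1O | intermediate
18 | 3,19-O-isopropylidene-andrographolide | C=C1CC[C@@H]2[C@](C)(COC(C)(C)O3)[C@H]3CC[C@@]2(C)[C@@H]1C/C=C1/C(=O)OC[C@H]1O | intermediate
19 | 14-O-acetyl-3,19-O-isopropylidene-andrographolide | C=C1CC[C@@H]2[C@](C)(COC(C)(C)O3)[C@H]3CC[C@@]2(C)[C@@H]1C/C=C1/C(=O)OC[C@H]1OC(C)=O | intermediate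
20 | 14-O-acetylandrographolide, (3S,4E)-4-{2-[(1R,4aS,5R,6R,8aS)-6-hydroxy-5-(hydroxymethyl)-5,8a-dimethyl-2-methylidenedecahydronaphthalen-1-yl]ethylidene}-5-oxooxolan-3-yl acetate | C=C1CC[C@@H]2[C@](C)(CO)[C@H](O)CC[C@@]2(C)[C@@H]1C/C=C1/C(=O)OC[C@H]1OC(C)=O | target

**Totals**
Total step count: 14. Longest linear sequence: 14 steps (1 to 20); 3 and 7 are purchased and used directly.

**Three steps most likely to fail**

Step 7 (proposed new method). Risks are low or reversed enantioselectivity, a racemic background reaction of unbound substrate, and endocyclic alkene isomers from the termination. The fallback uses known auxiliary-controlled oxidative radical cyclisation; it sets out from 9 and comes back at 14. β-Keto ester 9 is transesterified with (1R,2S,5R)-(−)-8-phenylmenthol (DMAP cat., toluene, reflux, ethanol distilled off) to give the 8-phenylmenthyl polyene β-keto ester F1. Oxidative free-radical bicyclisation with Mn(OAc)3·2H2O and Cu(OAc)2 in the presence of Yb(OTf)3 (CF3CH2OH, −5 °C) gives the bicyclic 8-phenylmenthyl β-keto ester F2; the chelated auxiliary shields one face of the radical and Cu(OAc)2 oxidises the C8 radical to the exocyclic alkene. MeI/K2CO3 as in step 8 gives the C4-methylated 8-phenylmenthyl keto ester F3. LiAlH4 then aqueous HCl as in step 9 reduces ketone and ester, releases the auxiliary for recovery and, through 13, returns to tetraol 14.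

Step 10. The risk is that tin adds to C12 instead of C13 (wrong regioisomer), or that the polar stannane protodestannylates. The fallback sets out from 14 and comes back at 17, bypassing 15 and 16. Alkoxide-directed nickel-catalysed syn-hydrocarboxylation (Ni(cod)2 10 mol%, CsF, excess Et2Zn, CO2 1 atm, MeCN, rt) delivers CO2 to C13 next to the chelating zinc alkoxides and hydrogen to C12, giving the (E)-andrographolide seco acid F4 as its zinc salt. Acidic work-up (1 M HCl) lactonises it to andrographolide 17.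

Step 3. Risks are a modest yield, competing oxidation at the internal alkene (C7) or the doubly activated C11 methylene, and over-oxidation to the enal. The fallback sets out from 4 and comes back at 6, bypassing 5. NBS in THF/H2O at 0 °C gives the terminal bromohydrin F5, selective for the terminal trisubstituted alkene. K2CO3 in MeOH closes the terminal epoxide F6. Al(Oi-Pr)3 in refluxing toluene isomerises it to the secondary isopropenyl carbinol F7. PBr3 in Et2O at −10 °C then gives bromide 6 directly by E-selective SN2' transposition.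

**Further compounds**
F1 | step 7 | (1R,2S,5R)-5-methyl-2-(2-phenylpropan-2-yl)cyclohexyl (6E,10E)-14-[(4S)-2,2-dimethyl-1,3-dioxolan-4-yl]-6,10-dimethyl-3-oxotetradeca-6,10-dien-13-ynoate | O=C(CC(=O)CC/C(C)=C/CC/C(C)=C/CC#C[C@H]1COC(C)(C)O1)O[C@@H]1C[C@H](C)CC[C@H]1C(C)(C)c1ccccc1
F2 | step 7 | 8-phenylmenthyl ester analogue of 11 (C4–H, keto/enol) | C=C1CC[C@@H]2C(C(=O)O[C@@H]3C[C@H](C)CC[C@H]3C(C)(C)c3ccccc3)C(=O)CC[C@@]2(C)[C@@H]1CC#C[C@H]1COC(C)(C)O1
F3 | step 7 | 8-phenylmenthyl ester analogue of 12 (4β-methyl, 4α-ester) | C=C1CC[C@@H]2[C@](C)(C(=O)O[C@@H]3C[C@H](C)CC[C@H]3C(C)(C)c3ccccc3)C(=O)CC[C@@]2(C)[C@@H]1CC#C[C@H]1COC(C)(C)O1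
F4 | step 10 | (2E)-2-[(1S)-1,2-dihydroxyethyl]-4-[(1R,4aS,5R,6R,8aS)-6-hydroxy-5-(hydroxymethyl)-5,8a-dimethyl-2-methylidenedecahydronaphthalen-1-yl]but-2-enoic acid (andrographolide seco acid) | C=C1CC[C@@H]2[C@](C)(CO)[C@H](O)CC[C@@]2(C)[C@@H]1C/C=C(/C(=O)O)[C@H](O)CO
F5 | step 3 | (6E)-3-bromo-10-[(4S)-2,2-dimethyl-1,3-dioxolan-4-yl]-2,6-dimethyldec-6-en-9-yn-2-ol (C3 epimers) | CC(C)(O)C(Br)CC/C(C)=C/CC#C[C@H]1COC(C)(C)O1
F6 | step 3 | (4S)-4-[(4E)-7-(3,3-dimethyloxiran-2-yl)-5-methylhept-4-en-1-yn-1-yl]-2,2-dimethyl-1,3-dioxolane (epoxide epimers) | CC1(C)OC1CC/C(C)=C/CC#C[C@H]2COC(C)(C)O2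
F7 | step 3 | (6E)-10-[(4S)-2,2-dimethyl-1,3-dioxolan-4-yl]-2,6-dimethyldeca-1,6-dien-9-yn-3-ol (C3 epimers) | C=C(C)C(O)CC/C(C)=C/CC#C[C@H]1COC(C)(C)O1
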